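**Plan**

1. Labdane numbering is used: ring A = C1–C5, C10; ring B = C5–C10; C17 = exocyclic CH2; C18 = formyl carbon on C4; chain C11–C15; butenolide γ-carbon = C5′. Retrosynthetic cuts, in order: C15–C5′ (vinylogous aldol with a purchased butenolide ring), C9–C10 (ring B), C8=C17/C9–C11 (enyne metathesis), C6–C7 (propargylation), then C3–C4 and C5–C10 of ring A (Diels–Alder).
2. Forward: ring A by Diels–Alder; O6 and C18 tied as a γ-lactone; the C7–C15 arm grown on C6; ring B closed last by ionising a C10 tertiary alcohol onto a C17-silylated C8=C9 allylsilane; the lactone is then reduced to a lactol acetal and the butenolide appended.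
3. Enabling feature: O6 (equatorial on ring B) and C18 (equatorial on ring A) flank C5 and lie within bonding distance, so the five-membered ring C18–C4–C5–C6–O can be trans-fused to both rings. Before ring B exists this lactone fixes the sign of the C10–C5–C6–C7 torsion, so C9 can reach only the α lobe of a C10 cation.
4. Stereochemistry: C4/C5 from the (E)-dienophile and a chiral Lewis acid; C6 from attack on the lactone oxocarbenium ion anti to the C4 methyl; C9/C10 from the chair closure of the (Z)-allylsilane; C15/C5′ from a ligand-controlled vinylogous Mukaiyama aldol.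

Key step: step 14

Assumption: the facial sense of the two ligand-controlled steps (3 and 20) is taken as written, the enantiomeric ligand being used if the opposite sense is found; the target, drawn as the open 6-hydroxy-18-aldehyde, may rest in equilibrium with its 6,18-lactol.

**Route**

Step 1
Reactants: 1 2,2-dimethoxyacetaldehyde; 2 benzyl 2-bromopropanoate
Product: 5 benzyl (E)-4,4-dimethoxy-2-methylbut-2-enoate, via phosphonium bromide 3 (not isolated), via ylide 4 (not isolated)
Conditions: PPh3, sat. aq. NaHCO3, 25 °C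
Reagents that add atoms: none
Why: One-pot Wittig olefination with a stabilised α-methyl ylide formed in the flask, which should give the E enoate (ester trans to the acetal carbon).

Step 2
Reactants: 5 benzyl (E)-4,4-dimethoxy-2-methylbut-2-enoate
Product: 6 benzyl (E)-2-methyl-4-oxobut-2-enoate
Conditions: Amberlyst-15, acetone/H2O, rt
Reagents that add atoms: water, O
Why: Acid-catalysed acetal hydrolysis frees the conjugated aldehyde without touching the benzyl ester or the E geometry.

Step 3
Reactants: 6 benzyl (E)-2-methyl-4-oxobut-2-enoate; 7 (E)-buta-1,3-dien-1-yl acetate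
Product: 8 benzyl 5-acetoxy-6-formyl-1-methylcyclohex-3-ene-1-carboxylate (formyl trans to the ester and cis to the ring methyl; acetoxy cis to formyl)
Conditions: oxazaborolidine from (S)-α,α-diphenylprolinol and o-tolylboronic acid, activated with Tf2NH (20 mol%), CH2Cl2, −78 → −40 °C
Reagents that add atoms: none
Why: Catalytic enantioselective Diels–Alder reaction in which the Lewis-acid-bound formyl group directs the diene CH2 terminus to the methyl-bearing carbon (quaternary C4) and the acetoxy carbon to C5; suprafacial addition to the E dienophile fixes C4/C5 (ester trans to formyl) and the catalyst should select the enantioface.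

Step 4
Reactants: 8 Diels–Alder adduct
Product: 10 trans-fused 4-acetoxy-3-hydroxy-7a-methylhexahydro-2-benzofuran-1(3H)-one (anomeric mixture), via formyl acid 9 (not isolated)
Conditions: H2 (1 atm), Pd/C, EtOAc, rt
Reagents that add atoms: none
Why: Heterogeneous hydrogenation saturates the ring alkene and hydrogenolyses the benzyl ester, and the freed trans-disposed formyl acid should close by ring–chain tautomerism to the hydroxy lactone.

Step 5
Reactants: 10 hydroxy lactone
Product: 11 trans-fused 3,4-diacetoxy-7a-methylhexahydro-2-benzofuran-1(3H)-one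
Conditions: Ac2O, pyridine, DMAP (cat.), CH2Cl2, 0 °C → rt
Reagents that add atoms: acetic anhydride, CC(=O)OC(C)=O
Why: O-Acetylation of the lactol hydroxyl gives the anomeric acetate, a precursor of the cyclic acyloxocarbenium ion.

Step 6
Reactants: 11 diacetoxy lactone; 12 tributyl(propa-1,2-dien-1-yl)stannane
Product: 13 trans-fused 4-acetoxy-7a-methyl-3-(prop-2-yn-1-yl)hexahydro-2-benzofuran-1(3H)-one (propargyl on the face opposite to the 7a-methyl; labdane C6)
Conditions: BF3·OEt2, CH2Cl2, −78 → −30 °C
Reagents that add atoms: none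
Why: Lewis-acid ionisation to the bicyclic acyloxocarbenium ion and SE2′ propargylation by the allenylstannane (Hosomi–Sakurai type); the nucleophile should enter anti to the angular C4 methyl and the C10 acetoxy group, which sets C6.

Step 7
Reactants: 14 pent-1-en-4-yne
Product: 16 (E)-3-methylhexa-2,5-dien-1-ol, via alkenylalane 15 (not isolated)
Conditions: Me3Al, Cp2ZrCl2 (20 mol%), CH2Cl2, rt; then n-BuLi, (CH2O)n, THF, −78 °C → rt
Reagents that add atoms: trimethylaluminium, C[Al](C)C; formaldehyde (as paraformaldehyde), C=O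
Why: Zirconium-catalysed carboalumination (Negishi) adds Me–Al syn across the alkyne only, and hydroxymethylation of the derived alanate with retention should give the E allylic alcohol.

Step 8
Reactants: 16 (E)-3-methylhexa-2,5-dien-1-ol
Product: 17 tert-butyl{[(E)-3-methylhexa-2,5-dien-1-yl]oxy}diphenylsilane
Conditions: TBDPSCl, imidazole, DMF, rt
Reagents that add atoms: tert-butyl(chloro)diphenylsilane, CC(C)(C)[Si](Cl)(c1ccccc1)c1ccccc1
Why: Standard silylation of the primary allylic alcohol gives an ether that survives the Lewis-acid, Grignard and hydride steps ahead.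

Step 9
Reactants: 13 propargyl lactone; 17 silyl ether
Product: 18 trans-fused 4-acetoxy-3-[(3E,6E)-8-(tert-butyldiphenylsilyloxy)-6-methyl-2-methylideneocta-3,6-dien-1-yl]-7a-methylhexahydro-2-benzofuran-1(3H)-one
Conditions: 17 (3 equiv), second-generation Grubbs catalyst (5 mol%), CH2Cl2, 40 °C
Reagents that add atoms: none
Why: Cross enyne metathesis of a terminal alkyne with a terminal alkene gives the 2-substituted 1,3-diene with all atoms retained; the trisubstituted alkene is a spectator and the geometry of the new disubstituted bond is lost in the next step.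

Step 10
Reactants: 18 diene
Product: 19 trans-fused 4-acetoxy-3-[(2Z,6E)-8-(tert-butyldiphenylsilyloxy)-6-methyl-2-(triethylsilylmethyl)octa-2,6-dien-1-yl]-7a-methylhexahydro-2-benzofuran-1(3H)-one
Conditions: Et3SiH, iminopyridine iron catalyst Fe[2-(2,6-iPr2C6H3N=CMe)C5H4N]2 (5 mol%), toluene, rt
Reagents that add atoms: triethylsilane, CC[SiH](CC)CC
Why: Iron-catalysed 1,4-hydrosilylation of the s-cis diene should place silicon on the free CH2 terminus (C17) and hydrogen on C11, leaving the C8=C9 bond with the two former termini cis (CH2Si cis to C11, C7 trans to C11).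

Step 11
Reactants: 19 allylsilane acetate
Product: 20 the corresponding 4-hydroxy lactone (C10 alcohol)
Conditions: K2CO3, MeOH, 0 °C; then CSA (cat.), CH2Cl2, rt
Reagents that add atoms: none
Why: Transesterification removes the secondary acetate, and the hindered trans-fused lactone should survive or re-close on the acidic finish.

Step 12
Reactants: 20 C10 alcohol
Product: 21 the corresponding 4-oxo lactone (C10 ketone)
Conditions: Dess–Martin periodinane, NaHCO3, CH2Cl2, 0 °C
Reagents that add atoms: none
Why: Buffered Dess–Martin oxidation gives the ketone under neutral conditions that should spare the allylsilane and avoid β-elimination of the lactone oxygen or epimerisation at C5.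

Step 13
Reactants: 21 C10 ketone
Product: 22 trans-fused 4-hydroxy-4,7a-dimethyl-3-[(2Z,6E)-8-(tert-butyldiphenylsilyloxy)-6-methyl-2-(triethylsilylmethyl)octa-2,6-dien-1-yl]hexahydro-2-benzofuran-1(3H)-one (C10 epimers)
Conditions: MeMgBr, CeCl3, THF, −78 °C
Reagents that add atoms: methylmagnesium bromide, C[Mg]Br
Why: Organocerium 1,2-addition is weakly basic and should add to the ketone in preference to the hindered lactone; the new C10 centre need not be controlled because it becomes a planar cation.

Step 14
Reactants: 22 tertiary alcohol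
Product: 23 (13E)-15-(tert-butyldiphenylsilyloxy)labda-8(17),13-dien-18,6α-olide
Conditions: TiCl4, 2,6-di-tert-butyl-4-methylpyridine, CH2Cl2, −78 °C
Reagents that add atoms: none
Why: TiCl4 ionises the C10 tertiary alcohol to a ring A carbocation, which is captured in a 6-endo-trig, chair-like closure by C9 of the 2-substituted allylsilane; the β-silyl cation at C8 then loses silicon to leave the C8=C17 exocyclic methylene. The closest known reaction type is the allylsilane-terminated cation–olefin cyclisation (an SN1-type Hosomi–Sakurai alkylation of a tertiary cation), as used for exocyclic-methylene drimanes and labdanes and for allylsilane capping of tertiary polyisobutylene cations with TiCl4 and a hindered pyridine. Ring B is closed through the C9–C10 bond, between a quaternary and a tertiary carbon. C10 is controlled by the trans-fused lactone, which holds C7 on the face of C6 opposite to C10, so a chair is possible only when C9 adds to the α lobe of the cation (anti to C4), giving the trans ring fusion with C20 β; C9 is controlled by the alkene geometry, C11 being trans to C7 and therefore equatorial. The step needs ring closure to outrun proton loss from the cation and protodesilylation, which the six-ring intramolecular capture, the low temperature and the proton trap should secure; it also needs the alkene to form only at C8=C17, which the silicon on C17 secures, and the distant C13=C14 bond and allylic silyl ether are not expected to interfere.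

Step 15
Reactants: 23 decalin lactone
Product: 24 (13E)-15-(tert-butyldiphenylsilyloxy)-6α,18-epoxylabda-8(17),13-dien-18-ol (lactol, anomers)
Conditions: i-Bu2AlH, CH2Cl2, −78 °C
Reagents that add atoms: none
Why: Partial reduction of the lactone stops at the aluminium hemiacetal at low temperature and should give the lactol, which is the ring form of the target's 6-hydroxy-18-aldehyde.

Step 16
Reactants: 24 lactol
Product: 25 (13E)-15-(tert-butyldiphenylsilyloxy)-18-methoxy-6α,18-epoxylabda-8(17),13-diene (anomers)
Conditions: MeOH, PPTS (cat.), rt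
Reagents that add atoms: methanol, CO
Why: Acid-catalysed acetalisation masks the C18 aldehyde and the C6 hydroxyl together as one cyclic methyl acetal.

Step 17
Reactants: 25 methyl acetal
Product: 26 (13E)-18-methoxy-6α,18-epoxylabda-8(17),13-dien-15-ol
Conditions: Bu4NF, THF, rt
Reagents that add atoms: none
Why: Fluoride desilylation frees the primary allylic alcohol and leaves the acetal and alkenes untouched.

Step 18
Reactants: 26 allylic alcohol
Product: 27 (13E)-18-methoxy-6α,18-epoxylabda-8(17),13-dien-15-al
Conditions: MnO2, CH2Cl2, rt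
Reagents that add atoms: none
Why: Selective allylic oxidation with MnO2 should give the E enal without isomerisation.

Step 19
Reactants: 28 4-methylfuran-2(5H)-one
Product: 29 trimethyl[(4-methylfuran-2-yl)oxy]silane
Conditions: Me3SiOTf, Et3N, CH2Cl2, 0 °C
Reagents that add atoms: trimethylsilyl trifluoromethanesulfonate, C[Si](C)(C)OS(=O)(=O)C(F)(F)F
Why: Soft enolisation and O-silylation convert the purchased butenolide into its aromatic 2-silyloxyfuran, the dienolate equivalent for the vinylogous aldol.

Step 20
Reactants: 27 enal; 29 silyloxyfuran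
Product: 31 (5S)-5-[(1S,2E)-1-hydroxy-3-methyl-5-(decalin acetal)pent-2-en-1-yl]-4-methylfuran-2(5H)-one, that is the 15-hydroxy butenolide adduct of 27, via silyl ether 30 (not isolated)
Conditions: Ti(OiPr)4/(R)-BINOL (20 mol%), Et2O, −20 °C; then aq. citric acid
Reagents that add atoms: none
Why: Vinylogous Mukaiyama aldol in which the silyloxyfuran attacks through its γ-carbon; the open transition state should favour the syn (threo) adduct and the ligand the aldehyde face, setting C15 and C5′ as S,S without touching the acetal.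

Step 21
Reactants: 31 butenolide acetal
Product: 32 target hydroxy aldehyde (4R,5R,6S,9S,10R; 15S; 5′S)
Conditions: AcOH/THF/H2O, rt
Reagents that add atoms: water, O
Why: Mild acid hydrolysis of the cyclic methyl acetal releases the C6 hydroxyl and the non-enolisable C18 aldehyde; the butenolide, allylic alcohol and exocyclic alkene should tolerate it.

**Compound list**

1 | 2,2-dimethoxyacetaldehyde | COC(OC)C=O | starting material
2 | benzyl 2-bromopropanoate (racemic) | CC(Br)C(=O)OCc1ccccc1 | starting material
3 | [1-(benzyloxy)-1-oxopropan-2-yl]triphenylphosphonium bromide | CC(C(=O)OCc1ccccc1)[P+](c1ccccc1)(c1ccccc1)c1ccccc1.[Br-] | intermediate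
4 | benzyl 2-(triphenylphosphoranylidene)propanoate | CC(C(=O)OCc1ccccc1)=P(c1ccccc1)(c1ccccc1)c1ccccc1 | intermediate
5 | benzyl (E)-4,4-dimethoxy-2-methylbut-2-enoate | COC(OC)/C=C(\C)C(=O)OCc1ccccc1 | intermediate
6 | benzyl (E)-2-methyl-4-oxobut-2-enoate | O=C/C=C(\C)C(=O)OCc1ccccc1 | intermediate
7 | (E)-buta-1,3-dien-1-yl acetate | CC(=O)O/C=C/C=C | starting material
8 | benzyl 5-acetoxy-6-formyl-1-methylcyclohex-3-ene-1-carboxylate (formyl trans to ester, cis to methyl and to acetoxy) | O=C[C@@H]1[C@H](OC(C)=O)C=CC[C@@]1(C)C(=O)OCc1ccccc1 | intermediate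
9 | 3-acetoxy-2-formyl-1-methylcyclohexane-1-carboxylic acid (same configuration as 8) | O=C[C@@H]1[C@H](OC(C)=O)CCC[C@@]1(C)C(=O)O | intermediate
10 | trans-fused 4-acetoxy-3-hydroxy-7a-methylhexahydro-2-benzofuran-1(3H)-one (anomers) | OC2[C@@H]1[C@H](OC(C)=O)CCC[C@@]1(C)C(=O)O2 | intermediate
11 | trans-fused 3,4-diacetoxy-7a-methylhexahydro-2-benzofuran-1(3H)-one (anomers) | CC(=O)OC2[C@@H]1[C@H](OC(C)=O)CCC[C@@]1(C)C(=O)O2 | intermediate
12 | tributyl(propa-1,2-dien-1-yl)stannane | C=C=C[Sn](CCCC)(CCCC)CCCC | starting material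
13 | trans-fused 4-acetoxy-7a-methyl-3-(prop-2-yn-1-yl)hexahydro-2-benzofuran-1(3H)-one (propargyl anti to the 7a-methyl) | C#CC[C@H]2[C@@H]1[C@H](OC(C)=O)CCC[C@@]1(C)C(=O)O2 | intermediate
14 | pent-1-en-4-yne | C=CCC#C | starting material
15 | dimethyl[(E)-2-methylpenta-1,4-dien-1-yl]alumane | C=CC/C(C)=C/[Al](C)C | intermediate
16 | (E)-3-methylhexa-2,5-dien-1-ol | C=CC/C(C)=C/CO | intermediate
17 | tert-butyl{[(E)-3-methylhexa-2,5-dien-1-yl]oxy}diphenylsilane | C=CC/C(C)=C/CO[Si](c1ccccc1)(c1ccccc1)C(C)(C)C | intermediate
18 | trans-fused 4-acetoxy-3-[(3E,6E)-8-(tert-butyldiphenylsilyloxy)-6-methyl-2-methylideneocta-3,6-dien-1-yl]-7a-methylhexahydro-2-benzofuran-1(3H)-one | C=C(/C=C/C/C(C)=C/CO[Si](c1ccccc1)(c1ccccc1)C(C)(C)C)C[C@H]2[C@@H]1[C@H](OC(C)=O)CCC[C@@]1(C)C(=O)O2 | intermediate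
19 | trans-fused 4-acetoxy-3-[(2Z,6E)-8-(tert-butyldiphenylsilyloxy)-6-methyl-2-(triethylsilylmethyl)octa-2,6-dien-1-yl]-7a-methylhexahydro-2-benzofuran-1(3H)-one | CC[Si](CC)(CC)C/C(=C\CC/C(C)=C/CO[Si](c1ccccc1)(c1ccccc1)C(C)(C)C)C[C@H]2[C@@H]1[C@H](OC(C)=O)CCC[C@@]1(C)C(=O)O2 | intermediate
20 | 4-hydroxy analogue of 19 (C10 alcohol) | CC[Si](CC)(CC)C/C(=C\CC/C(C)=C/CO[Si](c1ccccc1)(c1ccccc1)C(C)(C)C)C[C@H]2[C@@H]1[C@H](O)CCC[C@@]1(C)C(=O)O2 | intermediate
21 | 4-oxo analogue of 19 (C10 ketone) | CC[Si](CC)(CC)C/C(=C\CC/C(C)=C/CO[Si](c1ccccc1)(c1ccccc1)C(C)(C)C)C[C@H]2[C@@H]1C(=O)CCC[C@@]1(C)C(=O)O2 | intermediate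
22 | 4-hydroxy-4,7a-dimethyl analogue of 19 (tertiary alcohol, C10 epimers) | CC[Si](CC)(CC)C/C(=C\CC/C(C)=C/CO[Si](c1ccccc1)(c1ccccc1)C(C)(C)C)C[C@H]2[C@@H]1C(C)(O)CCC[C@@]1(C)C(=O)O2 | intermediate
23 | (4R,5R,6S,9S,10R,13E)-15-(tert-butyldiphenylsilyloxy)labda-8(17),13-dien-18,6-olide | C=C1C[C@H](O3)[C@@H]2[C@](C)(CCC[C@@]2(C)C3=O)[C@H]1CC/C(C)=C/CO[Si](c1ccccc1)(c1ccccc1)C(C)(C)C | intermediate
24 | lactol of 23 (18-hydroxy-6α,18-epoxide, anomers) | C=C1C[C@H](O3)[C@@H]2[C@](C)(CCC[C@@]2(C)C3O)[C@H]1CC/C(C)=C/CO[Si](c1ccccc1)(c1ccccc1)C(C)(C)C | intermediate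
25 | 18-methoxy-6α,18-epoxide (methyl acetal of 24, anomers) | C=C1C[C@H](O3)[C@@H]2[C@](C)(CCC[C@@]2(C)C3OC)[C@H]1CC/C(C)=C/CO[Si](c1ccccc1)(c1ccccc1)C(C)(C)C | intermediate
26 | (13E)-18-methoxy-6α,18-epoxylabda-8(17),13-dien-15-ol | C=C1C[C@H](O3)[C@@H]2[C@](C)(CCC[C@@]2(C)C3OC)[C@H]1CC/C(C)=C/CO | intermediate
27 | (13E)-18-methoxy-6α,18-epoxylabda-8(17),13-dien-15-al | C=C1C[C@H](O3)[C@@H]2[C@](C)(CCC[C@@]2(C)C3OC)[C@H]1CC/C(C)=C/C=O | intermediate
28 | 4-methylfuran-2(5H)-one | CC1=CC(=O)OC1 | starting material
29 | trimethyl[(4-methylfuran-2-yl)oxy]silane | CC1=COC(O[Si](C)(C)C)=C1 | intermediate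
30 | 15-O-trimethylsilyl ether of 31 | C=C1C[C@H](O3)[C@@H]2[C@](C)(CCC[C@@]2(C)C3OC)[C@H]1CC/C(C)=C/[C@H](O[Si](C)(C)C)[C@H]1OC(=O)C=C1C | intermediate
31 | 18-methoxy-6α,18-epoxy acetal of the target, (15S,5′S) | C=C1C[C@H](O3)[C@@H]2[C@](C)(CCC[C@@]2(C)C3OC)[C@H]1CC/C(C)=C/[C@H](O)[C@H]1OC(=O)C=C1C | intermediate
32 | target, CNP0113661.1 | C=C1C[C@H](O)[C@@H]2[C@](C)(CCC[C@@]2(C)C=O)[C@H]1CC/C(C)=C/[C@H](O)[C@H]1OC(=O)C=C1C | target

**Summary**

Total step count: 21. Longest linear sequence: 18 steps (steps 1–6, 9–18, 20, 21).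

Steps most likely to fail:

Step 14. The tertiary cation may lose a proton to ring A olefins, or the alcohol may ionise sluggishly next to the lactone-bearing carbon, before C9 can add. The fallback sets out from 21 and returns at 23. Methylenation of the ketone (Zn, CH2Br2, TiCl4) gives the exocyclic olefin, the 4-methylidene lactone F1. Treatment of F1 with SnCl4 in CH2Cl2 at −78 °C, the proton-initiated allylsilane-terminated cyclisation known for polyene allylsilanes, forms the same C10 cation reversibly from the olefin and should close ring B under the same lactone control.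

Step 3. Enantioface selectivity may be poor, or turnover slow, with the β,β-disubstituted enal. The fallback sets out from 6 and 7 and returns at 13. Et2AlCl-promoted cycloaddition gives the racemate, 8 together with its enantiomer F2. Hydrogenation as in step 4 gives racemic hydroxy lactone, 10 together with its enantiomer F4, the latter through the enantiomeric formyl acid F3. Acid-catalysed exchange with (−)-menthol (CSA, toluene, reflux) gives two diastereomeric menthyl acetals, the menthyloxy lactone F5 from 10 and the menthyloxy lactone F6 from F4, which are separated by crystallisation or chromatography. F5 is itself an oxocarbenium precursor and is used in place of 11 under the conditions of step 6.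

Step 20. Facial selectivity at the aldehyde may be insufficient, or syn/anti control may erode. The fallback sets out from 27 and 29 and returns at 31. The addition is run without ligand control (Ti(OiPr)4/2,2′-biphenol, Et2O, −20 °C), giving the syn adducts as silyl ethers, 30 and the silyl ether F7 of the other syn isomer. Acidic work-up gives 31 and its (15R,5′R) diastereomer F8. These are diastereomers because the decalin is a single enantiomer, so they are separated by chromatography; F8 can be returned to 27 by base-induced retro-aldol cleavage.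

Further compounds

F1 | step 14 | 4-methylidene analogue of 21 (C10=CH2) | CC[Si](CC)(CC)C/C(=C\CC/C(C)=C/CO[Si](c1ccccc1)(c1ccccc1)C(C)(C)C)C[C@H]2[C@@H]1C(=C)CCC[C@@]1(C)C(=O)O2
F2 | step 3 | enantiomer of 8 | O=C[C@H]1[C@@H](OC(C)=O)C=CC[C@]1(C)C(=O)OCc1ccccc1
F3 | step 3 | enantiomer of 9 | O=C[C@H]1[C@@H](OC(C)=O)CCC[C@]1(C)C(=O)O
F4 | step 3 | enantiomer of 10 | OC2[C@H]1[C@@H](OC(C)=O)CCC[C@]1(C)C(=O)O2
F5 | step 3 | (−)-menthyl acetal of 10 (3-menthyloxy lactone) | CC(C)[C@@H]1CC[C@@H](C)C[C@H]1OC2[C@@H]3[C@H](OC(C)=O)CCC[C@@]3(C)C(=O)O2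
F6 | step 3 | (−)-menthyl acetal of F4 | CC(C)[C@@H]1CC[C@@H](C)C[C@H]1OC2[C@H]3[C@@H](OC(C)=O)CCC[C@]3(C)C(=O)O2
F7 | step 20 | 15-O-trimethylsilyl ether of F8 | C=C1C[C@H](O3)[C@@H]2[C@](C)(CCC[C@@]2(C)C3OC)[C@H]1CC/C(C)=C/[C@@H](O[Si](C)(C)C)[C@@H]1OC(=O)C=C1C
F8 | step 20 | (15R,5′R) diastereomer of 31 | C=C1C[C@H](O3)[C@@H]2[C@](C)(CCC[C@@]2(C)C3OC)[C@H]1CC/C(C)=C/[C@@H](O)[C@@H]1OC(=O)C=C1C
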